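**Strategy.** Ring A carries oxygen on C5, C6, C7 and C8, with the C5 and C8 oxygens para: a hidden 2,3-dimethoxyhydroquinone. Ring A is therefore cut at C8–C8a and C4a–C5, back to dimethyl squarate and a preformed 2-aryl-3-benzyloxypyran-4-one that carries rings C and B. Heating the squarate adduct opens the cyclobutenone to a dienylketene that closes onto the pyranone C5=C6 bond. This forges C8–C8a and delivers the 5,8-dihydroxy-6,7-dimethoxychromone in one operation, with the chelated 5-OH already distinguished from the 8-OH. The precursor is a racemic 4-hydroxy-2,3-dimethoxycyclobutenone bearing the tribenzylated 4-oxopyran-3-yl group at C4, made by adding the 5-magnesiated pyranone to dimethyl squarate.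

Key step: step 7

Remark on stereochemistry: the target has no stereocentre and is achiral, so no enantiocontrol is needed. The stereocentres of 5, 6, 13 and 15 are carried as racemates and all are erased on the way.

Remark on numbering: pyranone atoms are numbered O1, C2 (aryl), C3 (oxygen), C4 (carbonyl), C5, C6; chromone atoms in the usual way.

Remark on design: an oxidative furan ring expansion alone stops one oxidation level short of a 3-hydroxy-4-pyranone. The missing equivalent is carried in as the bromine of 3-bromofuran. Iodine is placed at pyranone C5 by directed metalation, because electrophilic iodination would attack the dialkoxy ring B.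

Step 1
Reactants: 1 2,5-dihydroxybenzaldehyde
Product: 2 2,5-bis(benzyloxy)benzaldehyde
Conditions: BnBr (2.3 equiv), K2CO3, DMF, 60 °C
Reagents that add atoms: benzyl bromide, BrCc1ccccc1
Why: Williamson etherification of both phenols, with mild heating to engage the hydrogen-bonded 2-hydroxyl; benzyl is chosen so that all three protecting groups fall in one neutral hydrogenolysis at the end.

Step 2
Reactants: 2 2,5-bis(benzyloxy)benzaldehyde; 3 3-bromofuran
Product: 5 [2,5-bis(benzyloxy)phenyl](3-bromofuran-2-yl)methanol (racemic), via 3-bromo-2-lithiofuran 4 (not isolated)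
Conditions: LDA, THF, −78 °C; then 2, −78 °C; aq. NH4Cl
Reagents that add atoms: none
Why: Directed deprotonation of 3-bromofuran at C2 (the position flanked by oxygen and bromine) and 1,2-addition of the furyllithium to the aldehyde, kept at −78 °C to prevent halogen migration; the carbinol centre forms as a racemate and is erased in step 3.

Step 3
Reactants: 5 [2,5-bis(benzyloxy)phenyl](3-bromofuran-2-yl)methanol
Product: 7 2-[2,5-bis(benzyloxy)phenyl]-3-hydroxy-4H-pyran-4-one, via 4-bromo-6-hydroxy-2H-pyran-3(6H)-one 6 (not isolated)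
Conditions: NBS (1.05 equiv), NaHCO3, THF–H2O, 0 °C; then aq. H2SO4 (to ca. 1 M), 70 °C
Reagents that add atoms: water, O
Why: Achmatowicz oxidative ring expansion gives 6 with the furan bromine at C4, and hot aqueous acid then hydrolyses this vinylogous bromide to the C4 carbonyl with loss of HBr and of the C6 hydroxyl (the halogen-mediated maltol-type route to 3-hydroxy-4-pyranones), so no second dose of halogen is needed in the presence of ring B.

Step 4
Reactants: 7 2-[2,5-bis(benzyloxy)phenyl]-3-hydroxy-4H-pyran-4-one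
Product: 8 3-benzyloxy-2-[2,5-bis(benzyloxy)phenyl]-4H-pyran-4-one
Conditions: BnBr, K2CO3, DMF, 50 °C
Reagents that add atoms: benzyl bromide, BrCc1ccccc1
Why: Williamson O-alkylation of the acidic pyranone enol, which also re-protects any ring-B phenol that the acidic step may have freed.

Step 5
Reactants: 8 3-benzyloxy-2-[2,5-bis(benzyloxy)phenyl]-4H-pyran-4-one
Product: 10 3-benzyloxy-2-[2,5-bis(benzyloxy)phenyl]-5-iodo-4H-pyran-4-one, via pyranon-5-ylzinc chloride 9 (not isolated)
Conditions: TMPZnCl·LiCl (1.3 equiv), THF, 25 °C; then I2, 0 °C; aq. Na2S2O3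
Reagents that add atoms: iodine, II
Why: Carbonyl-directed zincation of the γ-pyrone at the carbon α to C4=O (the way chromones are zincated at C3; here C3 is blocked, leaving only C5) followed by iodolysis of the C–Zn bond, which places iodine without an electrophilic iodinating agent that would attack ring B.

Step 6
Reactants: 10 3-benzyloxy-2-[2,5-bis(benzyloxy)phenyl]-5-iodo-4H-pyran-4-one; 11 dimethyl squarate
Product: 13 4-{5-benzyloxy-6-[2,5-bis(benzyloxy)phenyl]-4-oxo-4H-pyran-3-yl}-4-hydroxy-2,3-dimethoxycyclobut-2-en-1-one (racemic), via pyranon-5-ylmagnesium chloride 12 (not isolated)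
Conditions: iPrMgCl·LiCl (1.1 equiv), THF, −40 °C; then cannulate into 11 (1.2 equiv), THF, −78 °C; aq. NH4Cl at −78 °C
Reagents that add atoms: none
Why: Iodine–magnesium exchange on the α-iodo-β-alkoxy enone gives a carbonyl-chelated alkenyl Grignard reagent that adds 1,2 to one squarate carbonyl (the standard entry to 4-hydroxycyclobutenones), with a cold neutral quench to avoid acid-induced loss of methanol; the carbinol centre forms as a racemate and becomes sp2 C5 in step 7.

Step 7
Reactants: 13 4-{5-benzyloxy-6-[2,5-bis(benzyloxy)phenyl]-4-oxo-4H-pyran-3-yl}-4-hydroxy-2,3-dimethoxycyclobut-2-en-1-one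
Product: 16 3-benzyloxy-2-[2,5-bis(benzyloxy)phenyl]-5,8-dihydroxy-6,7-dimethoxy-4H-chromen-4-one, via dienylketene 14 (not isolated), via 8aH-chromene-4,8-dione 15 (not isolated)
Conditions: degassed toluene (0.01 M), 110 °C, Ar (p-xylene, 135 °C if slow); aq. Na2S2O4 wash
Reagents that add atoms: none
Why: Heat opens the cyclobutenone by conrotatory 4π electrocyclic ring opening to dienylketene 14; the ketene carbon then bonds to pyranone C6 in a 6π electrocyclisation (six-membered ring A, new bond C8–C8a) to give dienone 15, and a proton shift from C8a to the C8 oxygen aromatises it to the hydroquinone. The closest known reaction type is the thermal ring expansion of 4-aryl-, 4-heteroaryl- and 4-alkenyl-4-hydroxycyclobutenones to hydroquinones (Moore rearrangement), with the pyranone C5=C6 bond playing the part of the alkene. No stereocentre survives: the carbinol centre of 13 becomes sp2 C5 and the transient C8a centre of 15 is lost on enolisation. The step needs outward rotation of the 4-hydroxyl, which is the intrinsic preference of a donor substituent and places the pyranonyl group, not the hydroxyl, next to the ketene (inward hydroxyl would lactonise to a butenolide). Regiochemistry is fixed by the substrate: the pyranone carbon bearing the cyclobutenone has the carbonyl carbon C4 on one side and C6 on the other, so closure can only use C5=C6, and the squarate methoxyls must end at C6 and C7 with the former carbinol oxygen at C5 beside the C4 carbonyl. Dilute, oxygen-free conditions protect the ketene and the air-sensitive hydroquinone.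

Step 8
Reactants: 16 3-benzyloxy-2-[2,5-bis(benzyloxy)phenyl]-5,8-dihydroxy-6,7-dimethoxy-4H-chromen-4-one
Product: 17 3-benzyloxy-2-[2,5-bis(benzyloxy)phenyl]-5-hydroxy-6,7,8-trimethoxy-4H-chromen-4-one
Conditions: MeI (1.1 equiv), K2CO3 (1.1 equiv), degassed acetone, rt, Ar
Reagents that add atoms: iodomethane, CI
Why: Williamson O-methylation that should take only the 8-hydroxyl, because the 5-hydroxyl is locked in a hydrogen bond to the C4 carbonyl and is much less acidic and nucleophilic under limiting base and reagent.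

Step 9
Reactants: 17 3-benzyloxy-2-[2,5-bis(benzyloxy)phenyl]-5-hydroxy-6,7,8-trimethoxy-4H-chromen-4-one
Product: 18 2-(2,5-dihydroxyphenyl)-3,5-dihydroxy-6,7,8-trimethoxy-4H-chromen-4-one
Conditions: H2 (1 atm), 10% Pd/C, EtOAc–MeOH, rt; filtration under Ar
Reagents that add atoms: none
Why: Catalytic hydrogenolysis cleaves the three benzyl ethers under neutral conditions that should leave the methyl ethers and the chromone C2=C3 bond intact and avoid base-promoted oxidation of the free hydroquinone ring B.

**Compound list**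

1 | 2,5-dihydroxybenzaldehyde | O=Cc1cc(O)ccc1O | starting material
2 | 2,5-bis(benzyloxy)benzaldehyde | O=Cc1cc(OCc2ccccc2)ccc1OCc1ccccc1 | intermediate
3 | 3-bromofuran | Brc1ccoc1 | starting material
4 | 3-bromo-2-lithiofuran | [Li]c1occc1Br | intermediate
5 | [2,5-bis(benzyloxy)phenyl](3-bromofuran-2-yl)methanol (racemic) | OC(c1occc1Br)c1cc(OCc2ccccc2)ccc1OCc1ccccc1 | intermediate
6 | 2-[2,5-bis(benzyloxy)phenyl]-4-bromo-6-hydroxy-2H-pyran-3(6H)-one (racemic, diastereomer mixture) | OC1OC(c2cc(OCc3ccccc3)ccc2OCc2ccccc2)C(=O)C(Br)=C1 | intermediate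
7 | 2-[2,5-bis(benzyloxy)phenyl]-3-hydroxy-4H-pyran-4-one | O=c1ccoc(-c2cc(OCc3ccccc3)ccc2OCc2ccccc2)c1O | intermediate
8 | 3-benzyloxy-2-[2,5-bis(benzyloxy)phenyl]-4H-pyran-4-one | O=c1ccoc(-c2cc(OCc3ccccc3)ccc2OCc2ccccc2)c1OCc1ccccc1 | intermediate
9 | {5-benzyloxy-6-[2,5-bis(benzyloxy)phenyl]-4-oxo-4H-pyran-3-yl}zinc chloride | O=c1c([Zn]Cl)coc(-c2cc(OCc3ccccc3)ccc2OCc2ccccc2)c1OCc1ccccc1 | intermediate
10 | 3-benzyloxy-2-[2,5-bis(benzyloxy)phenyl]-5-iodo-4H-pyran-4-one | O=c1c(I)coc(-c2cc(OCc3ccccc3)ccc2OCc2ccccc2)c1OCc1ccccc1 | intermediate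
11 | dimethyl squarate (3,4-dimethoxycyclobut-3-ene-1,2-dione) | COC1=C(OC)C(=O)C1=O | starting material
12 | {5-benzyloxy-6-[2,5-bis(benzyloxy)phenyl]-4-oxo-4H-pyran-3-yl}magnesium chloride | O=c1c([Mg]Cl)coc(-c2cc(OCc3ccccc3)ccc2OCc2ccccc2)c1OCc1ccccc1 | intermediate
13 | 4-{5-benzyloxy-6-[2,5-bis(benzyloxy)phenyl]-4-oxo-4H-pyran-3-yl}-4-hydroxy-2,3-dimethoxycyclobut-2-en-1-one (racemic) | COC1=C(OC)C(O)(c2coc(-c3cc(OCc4ccccc4)ccc3OCc3ccccc3)c(OCc3ccccc3)c2=O)C1=O | intermediate
14 | (3Z)-4-{5-benzyloxy-6-[2,5-bis(benzyloxy)phenyl]-4-oxo-4H-pyran-3-yl}-4-hydroxy-2,3-dimethoxybuta-1,3-dien-1-one (hydroxyl trans to the ketene-bearing carbon) | O=C=C(OC)/C(OC)=C(/O)c1coc(-c2cc(OCc3ccccc3)ccc2OCc2ccccc2)c(OCc2ccccc2)c1=O | intermediate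
15 | 3-benzyloxy-2-[2,5-bis(benzyloxy)phenyl]-5-hydroxy-6,7-dimethoxy-8aH-chromene-4,8-dione (racemic at C8a) | COC1=C(OC)C(=O)C2OC(c3cc(OCc4ccccc4)ccc3OCc3ccccc3)=C(OCc3ccccc3)C(=O)C2=C1O | intermediate
16 | 3-benzyloxy-2-[2,5-bis(benzyloxy)phenyl]-5,8-dihydroxy-6,7-dimethoxy-4H-chromen-4-one | COc1c(OC)c(O)c2c(=O)c(OCc3ccccc3)c(-c3cc(OCc4ccccc4)ccc3OCc3ccccc3)oc2c1O | intermediate
17 | 3-benzyloxy-2-[2,5-bis(benzyloxy)phenyl]-5-hydroxy-6,7,8-trimethoxy-4H-chromen-4-one | COc1c(OC)c(O)c2c(=O)c(OCc3ccccc3)c(-c3cc(OCc4ccccc4)ccc3OCc3ccccc3)oc2c1OC | intermediate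
18 | 2-(2,5-dihydroxyphenyl)-3,5-dihydroxy-6,7,8-trimethoxy-4H-chromen-4-one (achiral) | COc1c(OC)c(O)c2c(=O)c(O)c(-c3cc(O)ccc3O)oc2c1OC | target

**Step count.** Total: 9 steps. Longest linear sequence: 9 steps (1 to 18); 3-bromofuran and dimethyl squarate enter as purchased building blocks.

**Steps most likely to fail**

Step 7. The ring opening may take the wrong rotational sense, so that the hydroxyl lactonises onto the ketene. The ketene may also fail to close onto the electron-poor pyranone double bond, or the hydroquinone may oxidise during isolation. Fallback: ring A is brought in ready-made, setting out from aldehyde 2 and coming back at target 18. Claisen–Schmidt condensation of 2 with commercial 1-(2-hydroxy-3,4,5,6-tetramethoxyphenyl)ethanone (CC(=O)c1c(O)c(OC)c(OC)c(OC)c1OC; KOH, EtOH, rt) should give the chalcone (E)-3-[2,5-bis(benzyloxy)phenyl]-1-(2-hydroxy-3,4,5,6-tetramethoxyphenyl)prop-2-en-1-one F1. Oxidative cyclisation (cat. I2, DMSO, 120 °C) should give the flavone 2-[2,5-bis(benzyloxy)phenyl]-5,6,7,8-tetramethoxy-4H-chromen-4-one F2. C3 hydroxylation by epoxidation and acid-catalysed opening (dimethyldioxirane, acetone–CH2Cl2; then cat. TsOH) should give the flavonol 2-[2,5-bis(benzyloxy)phenyl]-3-hydroxy-5,6,7,8-tetramethoxy-4H-chromen-4-one F3. BCl3 (CH2Cl2, −78 to 0 °C) should then remove both benzyl groups and, by chelation control, only the 5-O-methyl group, arriving at 18.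

Step 5. The zincation may be slow, or may take place at C6 beside the ring oxygen instead of at C5. Fallback: the iodine is placed by ring opening and iodocyclisation, setting out from 8 and coming back at 10. Pyrrolidine (MeOH, 50 °C) should add at the unsubstituted C6 and open the ring to the enaminone 2-benzyloxy-1-[2,5-bis(benzyloxy)phenyl]-1-hydroxy-5-(pyrrolidin-1-yl)penta-1,4-dien-3-one F4. Iodine (CHCl3, rt) should then iodinate the enamine carbon and reclose the ring with loss of pyrrolidine, as in the enaminone route to 3-iodochromones, giving 10.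

Step 3. NBS may brominate ring B in competition with the less electron-rich bromofuran, the hydrolytic rearrangement may stall, or acid may cleave benzyl ethers. Fallback: the classical bromine-free sequence, setting out from aldehyde 2 and coming back at 7. 2-Lithiofuran (furan, n-BuLi, THF, 0 °C) should add to 2 to give [2,5-bis(benzyloxy)phenyl](furan-2-yl)methanol F5. Achmatowicz ring expansion (NBS, NaHCO3, THF–H2O, 0 °C; the unsubstituted furan reacts far faster than ring B) should give 2-[2,5-bis(benzyloxy)phenyl]-6-hydroxy-2H-pyran-3(6H)-one F6. Methyl glycoside formation (HC(OMe)3, BF3·OEt2, −20 °C) should give 2-[2,5-bis(benzyloxy)phenyl]-6-methoxy-2H-pyran-3(6H)-one F7. Nucleophilic epoxidation of the enone (H2O2, cat. NaOH, MeOH, 0 °C) should give 2-[2,5-bis(benzyloxy)phenyl]-4,5-epoxy-6-methoxytetrahydropyran-3-one F8. Warm aqueous acid (1 M H2SO4–dioxane, 80 °C) should isomerise the epoxy ketone to the diosphenol and expel methanol, giving 7.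

**Further compounds**

F1 | step 7 | (E)-3-[2,5-bis(benzyloxy)phenyl]-1-(2-hydroxy-3,4,5,6-tetramethoxyphenyl)prop-2-en-1-one | COc1c(OC)c(OC)c(C(=O)/C=C/c2cc(OCc3ccccc3)ccc2OCc2ccccc2)c(O)c1OC
F2 | step 7 | 2-[2,5-bis(benzyloxy)phenyl]-5,6,7,8-tetramethoxy-4H-chromen-4-one | COc1c(OC)c(OC)c2c(=O)cc(-c3cc(OCc4ccccc4)ccc3OCc3ccccc3)oc2c1OC
F3 | step 7 | 2-[2,5-bis(benzyloxy)phenyl]-3-hydroxy-5,6,7,8-tetramethoxy-4H-chromen-4-one | COc1c(OC)c(OC)c2c(=O)c(O)c(-c3cc(OCc4ccccc4)ccc3OCc3ccccc3)oc2c1OC
F4 | step 5 | 2-benzyloxy-1-[2,5-bis(benzyloxy)phenyl]-1-hydroxy-5-(pyrrolidin-1-yl)penta-1,4-dien-3-one (enol form, 4E) | O=C(/C=C/N1CCCC1)C(OCc1ccccc1)=C(O)c1cc(OCc2ccccc2)ccc1OCc1ccccc1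
F5 | step 3 | [2,5-bis(benzyloxy)phenyl](furan-2-yl)methanol (racemic) | OC(c1ccco1)c1cc(OCc2ccccc2)ccc1OCc1ccccc1
F6 | step 3 | 2-[2,5-bis(benzyloxy)phenyl]-6-hydroxy-2H-pyran-3(6H)-one (racemic, diastereomer mixture) | OC1OC(c2cc(OCc3ccccc3)ccc2OCc2ccccc2)C(=O)C=C1
F7 | step 3 | 2-[2,5-bis(benzyloxy)phenyl]-6-methoxy-2H-pyran-3(6H)-one (racemic, diastereomer mixture) | COC1OC(c2cc(OCc3ccccc3)ccc2OCc2ccccc2)C(=O)C=C1
F8 | step 3 | 2-[2,5-bis(benzyloxy)phenyl]-4,5-epoxy-6-methoxytetrahydropyran-3-one (racemic, diastereomer mixture) | COC1OC(c2cc(OCc3ccccc3)ccc2OCc2ccccc2)C(=O)C2OC12
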